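Count the half-lives.

| setting | east | north | dawn | autumn |
|---|---|---|---|---|
| solid substrate | 0.043 M | 0.11 M | 0.050 M | 0.16 M |
| temperature | −45 °C | −25 °C |  |  |
| remark | run made earlier | run made earlier | at −10 °C throughout | at −40 °C until 3.0 min, from then on at −10 °C |
| time |  |  | 10 min | 10 min |

| run | time / min | target / % | isomer of the product / % | solid substrate / % |
|---|---|---|---|---|
| east | 1.00 | 3.6 | 0.6 | 0 |
| east | 2.00 | 8.1 | 1.1 | 0.1 |
| east | 3.00 | 12.0 | 1.6 | 0 |
| east | 4.00 | 15.1 | 2.6 | 0 |
| east | 5.00 | 17.8 | 2.2 | 0 |
| north | 0.200 | 1.4 | 0.1 | 86.5 |
| north | 0.667 | 8.9 | 1.7 | 60.0 |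
| north | 1.33 | 17.8 | 5.1 | 32.2 |
| north | 2.00 | 25.5 | 8.6 | 10.7 |
| north | 2.50 | 29.1 | 11.1 | 0 |

(scatter of a reading: 0.3 percentage points)

- solid, in amounts per volume of the solution: solid substrate
- at the start none of the solid substrate is in solution
- what has only dissolved of solid substrate counts as not reacted
- a reading or a percentage of target counts all its forms, free or not

- the winner by share of target in all that became target or isomer of the product; "neither" if no more than 2 percentage points parts them (dawn / autumn / neither)
- share of target in all that became target or isomer of the product, dawn
- share of target in all that became target or isomer of the product, autumn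

Two sets of readings offer a share of target at once. The east flask at −45 °C holds 17.8% target and 2.2% isomer of the product after 5.00 min, a share of 89.0%. The north flask at −25 °C gains the two in the ratio 1.44 over its last interval, a share of 59.0%. That figure is rough, since each gain is a difference of readings good to 0.3 percentage points. The two shares part by 30 points, so one of them cheats.

A clock tells which. In the east flask the solid reads about nil, and target grows by 0.0405 min⁻¹ of the charge. In the north flask's first interval, target grows at 0.776 min⁻¹, counted on the 20.7% dissolved and unreacted on average. In logarithms:

between −45 °C and −25 °C: 1.28 powers of ten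

on to −10 °C, along the same line: 0.960 more, so 7.10 min⁻¹

The half-life of dissolved material going to target at −10 °C is then 0.0976 min.

The east run lasted 0.292 of its own half-lives and the north run 2.80. Across the north run the gain ratio falls from 4.69 to 1.44. So the east share is a ratio of speeds, not of resting places (kinetic against thermodynamic control), and it is the one that cheats. Dawn has 102 half-lives and autumn's warm stretch 71.7. This reckoning therefore puts both flasks near 59.0%, with neither ahead.

The forecast, holding that “isomer runs one order higher in dissolved substrate”, named dawn, with 70% for dawn (64% to 77%) and 51% for autumn (44% to 59%).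

Dawn gives 59.9% and autumn 60.5%, so the answer is neither: they stand 0.60 points apart, less than 2 points.

    starting material ⇌ target (K = 0.540, k = 0.120 min⁻¹, Ea = 74.0 kJ mol⁻¹, ΔH = −1.00 kJ mol⁻¹)
    starting material + target ⇌ idle adduct, settled at all times (K = 3.00 M⁻¹, ΔH = −32.0 kJ mol⁻¹)
    solid substrate ⇌ starting material, rate k3*(cs3 - [starting material]) while solid is left; crystals form when [starting material] > cs3 (solubility = 0.0930 M, k = 0.890 min⁻¹)
    starting material ⇌ isomer of the product (K = 0.700, k = 0.0140 min⁻¹, Ea = 77.0 kJ mol⁻¹, ΔH = −12.0 kJ mol⁻¹)
    (constants at −40 °C)

The reckoned 0.0976 min stands beside 0.074 min, the half-life of starting material by the forward path to target alone in autumn at 10.0 min. The 7.00 min of warmth in autumn are 71.7 of the reckoned half-lives and 94.1 of the forward ones, and left for 100 min autumn stands at 60.5%. The flask charged with 0.27 M, otherwise like autumn, has the same 7.00 min of warmth and ends at 60.6%, with 35.9% solid substrate still there.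

The readings stem from a simulated flask from invented constants; the scatter is artificial.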